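## Analysis of the target

- Target 24 is a 1,4-diaryl-tetrahydro-1H,3H-furo[3,4-c]furan: two tetrahydrofuran rings cis-fused through C3a–C6a. Numbering used here: C1 (bears ring A, 4-hydroxy-3-methoxyphenyl), O2, C3, C3a, C4 (bears ring B, 3-hydroxy-4,5-dimethoxyphenyl), O5, C6, C6a.
- The four contiguous stereocentres are (1S,3aR,4S,6aR). The bridgehead hydrogens are cis, and each aryl group sits on the convex face: ring A trans to C6, ring B trans to C3.
- The core has a twofold shape but carries two different arenes, so dimerisation of one C6–C3 unit is excluded; the halves must be introduced separately and the absolute configuration imposed.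
- C1–O2 and C4–O5 are benzylic ether bonds to electron-rich arenes. They ionise under acid (epimerisation at C1 or C4) and can be hydrogenolysed. The two phenols are oxidisable and must be masked through carbenoid, photochemical and radical steps.
- The difficulty is to set the cis fusion and both benzylic centres without passing through benzylic cations that would erase the configuration at C1.
- The strategy rests on C4–H. It is benzylic and alpha to O5, hence weak, and it lies five atoms from C3a along C3a–C6a–C6–O5–C4. An excited carbonyl at C3a can reach it through a seven-membered transition state, and the tether C6a–C6–O5 then allows only a cis-fused closure.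

## Retrosynthetic reasoning

**24 to 23.** The phenols are unmasked last. Both arenes are carried as benzyl ethers from the aldehyde stage, because free phenols would react with the diazo and carbenoid intermediates and quench the excited ketone.

**23 to 22 to 21 (C3a–H back to C3a–O).** The bridgehead hydrogen is traced to a tertiary alcohol through its methyl oxalate. The oxygen at C3a is the residue of the carbonyl that the key step needs. A radical reduction removes it without touching the benzylic C–O bonds, and the bicyclo[3.3.0] frame returns only the cis fusion.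

**21 to 20 (cut C3a–C4).** This is the only skeletal bond of ring C3a–C4–O5–C6–C6a that is not an ether bond. Cutting it leaves ketone 20, in which ring B hangs on a plain benzylic ether. The forward reaction must abstract the C4 hydrogen with the excited C3a carbonyl and close the resulting 1,5-biradical, setting C3a and C4 in one operation. No activating group is needed at C4.

**20 to 19 to 18 (cut O2–C3; C6a epimer).** The furanone is opened at the ether bond next to the ketone, giving hydroxy diazoketone 18; forward, a rhodium carbenoid inserts into the O–H bond. C6a is alpha to the ketone, so the cis isomer 19 from a syn aldol can be equilibrated to trans 20. Only C1 must therefore be set absolutely.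

**18 to 17 to 15 (cut C3–C3a).** The diazoketone comes from carboxylic acid 15 and a one-carbon diazo unit. The hydroxyl is silylated (17) so that the acid can be activated.

**15 to 14 to 13 to 9 + 10 (cut C1–C6a).** An auxiliary-controlled syn aldol between imide 9 and aldehyde 10 sets C1 as S. The acyl carbon becomes C3a, the alpha carbon C6a.

**9 to 6 + 7; 6 to 3 + 4 (cut N–acyl; cut O5–C6).** Acid 6 is the oxa-Michael adduct of benzylic alcohol 3 with acrylate 4, which supplies C6, C6a and C3a. Auxiliary 7 is attached by N-acylation.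

**3 to 2 to 1.** Alcohol 3 is the reduced, O-benzylated form of aldehyde 1; its carbonyl carbon becomes C4.

## Alternatives that were turned down

**Alternative 1:** Conjugate addition–aldol on a chiral butenolide.
- Disconnection: C3a–C4 and C1–C6a are cut together. The chain C3–C3a–C6a–C6 comes from menthyloxybutenolide A1, C4 with ring B from dithiane A2 (as its 2-lithio derivative), C1 with ring A from aldehyde 10.
- Forward key step: lithiated A2 adds 1,4 to A1 anti to the acetal substituent and the lactone enolate is trapped by 10, giving adduct A3.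
- For: three components are joined in one flask by a very reliable reaction class, both bridgehead centres are set by a cheap auxiliary, and the route is convergent.
- Against: A3 contains no ring of the target. Dithiane removal in the presence of electron-rich arenes, reduction of ketone, lactone and acetal, and two acid-mediated etherifications follow. These close the rings through benzylic cations, so C1 and C4 are set only by thermodynamic preference.
- Comparison: this alternative is at least as short overall and is stronger on convergence and on the reliability of the C–C bond formations. The chosen route offers instead a key step that forms the bicycle with its fusion directly, three simple steps after it, and no ionisation at a benzylic carbon, so the C1 configuration set in the aldol is never put at risk.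

**Alternative 2:** Double cyclocarbonylation of an ene-1,4-diol.
- Disconnection: C6–C6a, C3–C3a, O5–C6 and O2–C3 are cut, leading to (E)-ene-diol A4.
- Forward key step: oxidative carbonylation with divalent palladium adds two carbonyl carbons syn across the alkene, and both carbinol oxygens lactonise to bis-lactone A5.
- For: four bonds and both rings in one step, the highest bond count per step of all the options.
- Against: the carbinols of A4 are benzylic and allylic, so they are prone to ionisation and to oxidation by divalent palladium. The first acyl-palladation must close a five-membered ring containing both alkene carbons (an endo mode), which competes poorly with beta-hydride elimination. Face selectivity rests only on the substrate. Two lactone carbonyls must then be reduced to CH2, typically via lactols and Lewis-acid silane reduction, which again threatens C1 and C4.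
- Comparison: more ambitious per step, but the ring-forming mode has no close precedent on such a substrate, whereas the photocyclisation of beta-alkoxy ketones is a known reaction type. After the key step the chosen route needs only a deoxygenation, not a double carbonyl removal.

**Alternative 3:** Ring B by cyclobutenone benzannulation.
- Disconnection: the ring B bond between the hydroxyl-bearing carbon and the adjacent CH is cut, leading to alkenylcyclobutenone A6 attached at C4 of a preformed furofuran.
- Forward key step: thermolysis opens A6 to a dienylketene whose six-electron electrocyclisation and tautomerisation give mono-benzyl ether A7.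
- For: the oxygenation pattern of ring B arises regiospecifically under neutral thermal conditions, and the ring B phenol is liberated while ring A stays protected.
- Against: the arene is not the problem of this target, since aldehyde 1 delivers ring B intact. The whole bicycle with four stereocentres must be built beforehand with a non-aromatic substituent at C4, which removes the benzylic activation that the convenient ways of setting C4 depend on. Several extra steps are spent on the cyclobutenone.
- Comparison: longer, and it solves a regiochemical question that does not arise here. The chosen route spends its key step on the real difficulty, the C3a–C4 bond and the ring fusion.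

Key step: step 11

## Route

Remark: Ar-A = 4-(benzyloxy)-3-methoxyphenyl (protected ring A); Ar-B = 3-(benzyloxy)-4,5-dimethoxyphenyl (protected ring B). Compounds 1, 4, 7 and 10 are taken as purchasable.

Step 1
Reactants: 1 3-hydroxy-4,5-dimethoxybenzaldehyde
Product: 2 3-(benzyloxy)-4,5-dimethoxybenzaldehyde
Conditions: BnBr, K2CO3, DMF, rt
Reagents that add atoms: benzyl bromide, BrCc1ccccc1
Why: Williamson etherification of the phenoxide; the aldehyde is inert to carbonate and the benzyl ether withstands every later step up to the final hydrogenolysis.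

Step 2
Reactants: 2 3-(benzyloxy)-4,5-dimethoxybenzaldehyde
Product: 3 [3-(benzyloxy)-4,5-dimethoxyphenyl]methanol
Conditions: NaBH4, MeOH–THF, 0 °C
Reagents that add atoms: none
Why: Borohydride reduction of an aryl aldehyde to the benzylic alcohol; the aryl ethers are untouched.

Step 3
Reactants: 3 [3-(benzyloxy)-4,5-dimethoxyphenyl]methanol; 4 methyl acrylate
Product: 6 3-{[3-(benzyloxy)-4,5-dimethoxyphenyl]methoxy}propanoic acid, via methyl ester 5 (not isolated)
Conditions: KOt-Bu (10 mol%), THF, 0 °C to rt; then LiOH, H2O, rt; HCl work-up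
Reagents that add atoms: lithium hydroxide, [Li+].[OH-]
Why: Base-catalysed oxa-Michael addition of the benzylic alkoxide to the acrylate forms O5–C6, and saponification follows in the same flask; any transesterified ester converges on the same acid, and acid–base extraction removes unreacted 3.

Step 4
Reactants: 6 3-{[3-(benzyloxy)-4,5-dimethoxyphenyl]methoxy}propanoic acid; 7 (S)-4-benzyloxazolidin-2-one
Product: 9 (S)-4-benzyl-3-(3-{[3-(benzyloxy)-4,5-dimethoxyphenyl]methoxy}propanoyl)oxazolidin-2-one, via mixed pivalic anhydride 8 (not isolated)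
Conditions: t-BuCOCl, Et3N, THF, −20 °C; then LiCl, 7, −20 °C to rt
Reagents that add atoms: none
Why: N-acylation of the oxazolidinone through the mixed pivalic anhydride, which is attacked at the unhindered acyl carbon; the conditions are too weakly basic to enolise the imide and expel the beta-alkoxide.

Step 5
Reactants: 9 (S)-4-benzyl-3-(3-{[3-(benzyloxy)-4,5-dimethoxyphenyl]methoxy}propanoyl)oxazolidin-2-one; 10 4-(benzyloxy)-3-methoxybenzaldehyde
Product: 13 (S)-4-benzyl-3-[(2S,3S)-3-(Ar-A)-2-{[(Ar-B)methoxy]methyl}-3-hydroxypropanoyl]oxazolidin-2-one (syn aldol), via Z-dibutylboron enolate 11 (not isolated), via dibutylboron aldolate 12 (not isolated)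
Conditions: Bu2BOTf, i-Pr2NEt, CH2Cl2, −78 to 0 °C; 10, −78 to 0 °C; then pH 7 buffer, MeOH, H2O2
Reagents that add atoms: none
Why: Evans syn aldol: the Z boron enolate reacts through a Zimmerman–Traxler chair on the face away from the benzyl group of the auxiliary, which sets the carbinol carbon (C1) as S and the alpha carbon (C6a) syn to it; the enolate is kept cold so that the beta-alkoxide is not eliminated.

Step 6
Reactants: 13 syn aldol adduct
Product: 14 (S)-4-benzyl-3-[(2S,3S)-3-(Ar-A)-2-{[(Ar-B)methoxy]methyl}-3-[(tert-butyldimethylsilyl)oxy]propanoyl]oxazolidin-2-one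
Conditions: TBSOTf, 2,6-lutidine, CH2Cl2, 0 °C
Reagents that add atoms: tert-butyldimethylsilyl trifluoromethanesulfonate, CC(C)(C)[Si](C)(C)OS(=O)(=O)C(F)(F)F
Why: Silylation of the secondary benzylic alcohol, so that the carboxyl group can later be activated without O-acylation, lactonisation or retro-aldol cleavage.

Step 7
Reactants: 14 silylated aldol imide
Product: 15 (2S,3S)-3-(Ar-A)-2-{[(Ar-B)methoxy]methyl}-3-[(tert-butyldimethylsilyl)oxy]propanoic acid
Conditions: LiOH, H2O2, THF–H2O, 0 °C; Na2SO3; HCl
Reagents that add atoms: hydrogen peroxide (as LiOOH), OO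
Why: Hydroperoxide attacks the exocyclic imide carbonyl selectively and is not basic enough to epimerise the alpha centre; the auxiliary is recovered.

Step 8
Reactants: 15 silyloxy acid
Product: 17 (3S,4S)-4-(Ar-A)-3-{[(Ar-B)methoxy]methyl}-4-[(tert-butyldimethylsilyl)oxy]-1-diazobutan-2-one, via mixed isobutyl carbonic anhydride 16 (not isolated)
Conditions: i-BuOCOCl, N-methylmorpholine, THF, −20 °C; then CH2N2, Et2O, −20 °C to rt
Reagents that add atoms: diazomethane, C=[N+]=[N-]
Why: Acylation of diazomethane by the mixed anhydride (the first half of an Arndt–Eistert sequence) gives the alpha-diazoketone and introduces C3 under non-epimerising conditions.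

Step 9
Reactants: 17 silyloxy diazoketone
Product: 18 (3S,4S)-4-(Ar-A)-3-{[(Ar-B)methoxy]methyl}-1-diazo-4-hydroxybutan-2-one
Conditions: Bu4NF, AcOH, THF, 0 °C to rt
Reagents that add atoms: none
Why: Fluoride cleaves the Si–O bond; the acetic acid buffer keeps the medium non-basic, so the beta-hydroxy ketone should not undergo retro-aldol cleavage, and it is too weak an acid to protonate the diazoketone.

Step 10
Reactants: 18 hydroxy diazoketone
Product: 20 (4R,5S)-5-(Ar-A)-4-{[(Ar-B)methoxy]methyl}dihydrofuran-3(2H)-one (trans), via cis-furanone 19 (not isolated)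
Conditions: Rh2(OAc)4 (1 mol%), CH2Cl2, rt; then DBU (10 mol%), rt
Reagents that add atoms: none
Why: The rhodium carbenoid inserts into the O–H bond and closes the five-membered ring by O2–C3 bond formation, the hydroxyl ylide being fixed by fast proton transfer while attack on the ether oxygen is reversible; catalytic base then equilibrates C6a, alpha to the ketone, to the more stable trans isomer, and C1 is not enolisable and keeps its configuration.

Step 11
Reactants: 20 trans-furanone
Product: 21 (1S,3aS,4R,6aR)-1-(Ar-A)-4-(Ar-B)dihydro-1H,3H-furo[3,4-c]furan-3a(4H)-ol (cis-fused; bridgehead OH on the convex face; both aryl groups exo)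
Conditions: hν (medium-pressure Hg lamp, Pyrex, λ > 300 nm), degassed C6H6, 0.005 M, rt
Reagents that add atoms: none
Why: n,π* excitation of the C3a carbonyl makes its oxygen (not the carbon) abstract the benzylic, O5-activated hydrogen from C4 through a seven-membered transition state, leaving a ketyl radical at C3a and a benzylic alpha-oxy radical at C4. The 1,5-biradical collapses by C3a–C4 bond formation to the five-membered ring C3a–C4–O5–C6–C6a, a radical–radical recombination with no ring-closure constraint; the closest known reaction type is the Norrish–Yang photocyclisation of beta-alkoxy ketones to 3-hydroxytetrahydrofurans. C3a: the tether C6a–C6–O5 can deliver C4 only to the face of C3a cis to C6, so the fusion is cis and the new OH lies on the convex face. C4: during collapse the ring B aryl turns away from the C3 methylene and the concave face, so it should end exo. The selectivity needed is abstraction at C4–H only: the gamma atom on this side is O5, C6–H would need a five-membered transition state, C1–H lies in the ring out of reach of the in-plane oxygen orbital, and the PhCH2O hydrogens are remote, which is why the solution is kept dilute. Pyrex-filtered light excites the ketone rather than the arenes; alpha-cleavage is the competing channel and is partly reversed by recombination. The trans relation of C1 and C6a in 20 is carried unchanged into 21, so ring A ends exo.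

Step 12
Reactants: 21 3a-hydroxy furofuran
Product: 22 methyl (1S,3aS,4R,6aR)-1-(Ar-A)-4-(Ar-B)tetrahydro-1H,3H-furo[3,4-c]furan-3a(4H)-yl oxalate
Conditions: ClCOCO2Me, Et3N, DMAP, CH2Cl2, 0 °C to rt
Reagents that add atoms: methyl chlorooxoacetate, COC(=O)C(Cl)=O
Why: The very electrophilic acyl chloride, with DMAP catalysis, acylates even a hindered tertiary alcohol; the basic medium cannot ionise the benzylic ethers.

Step 13
Reactants: 22 tertiary methyl oxalate
Product: 23 (1S,3aR,4S,6aR)-1-(Ar-A)-4-(Ar-B)tetrahydro-1H,3H-furo[3,4-c]furan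
Conditions: Bu3SnH, AIBN, toluene, 110 °C
Reagents that add atoms: none
Why: Barton–McCombie-type radical deoxygenation: the stannyl radical adds to the oxalate carbonyl, and fragmentation gives the tertiary bridgehead radical at C3a, which takes hydrogen from Bu3SnH on the convex face, the only way to keep the bicyclo[3.3.0] frame cis-fused; C1, C4 and C6a are not involved, and an excess of hydride keeps ring-opening beta-scission from competing.

Step 14
Reactants: 23 di-O-benzyl furofuran
Product: 24 4-[(1S,3aR,4S,6aR)-4-(3-hydroxy-4,5-dimethoxyphenyl)tetrahydro-1H,3H-furo[3,4-c]furan-1-yl]-2-methoxyphenol (target)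
Conditions: H2 (1 atm), Pd/C, pyridine (0.5 equiv), EtOAc–MeOH, rt
Reagents that add atoms: none
Why: Hydrogenolysis of the two aryl benzyl ethers, which cleave much faster than the hindered cyclic benzylic ethers C1–O2 and C4–O5; pyridine moderates the catalyst against cleavage of alkyl benzylic ethers, and the reaction is stopped at full debenzylation.

## Compound list

1 | 3-hydroxy-4,5-dimethoxybenzaldehyde | COc1cc(C=O)cc(O)c1OC | starting material
2 | 3-(benzyloxy)-4,5-dimethoxybenzaldehyde | COc1cc(C=O)cc(OCc2ccccc2)c1OC | intermediate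
3 | [3-(benzyloxy)-4,5-dimethoxyphenyl]methanol | COc1cc(CO)cc(OCc2ccccc2)c1OC | intermediate
4 | methyl acrylate | C=CC(=O)OC | starting material
5 | methyl 3-{[3-(benzyloxy)-4,5-dimethoxyphenyl]methoxy}propanoate (not isolated) | COC(=O)CCOCc1cc(OC)c(OC)c(OCc2ccccc2)c1 | intermediate
6 | 3-{[3-(benzyloxy)-4,5-dimethoxyphenyl]methoxy}propanoic acid | OC(=O)CCOCc1cc(OC)c(OC)c(OCc2ccccc2)c1 | intermediate
7 | (S)-4-benzyloxazolidin-2-one | O=C1OC[C@H](Cc2ccccc2)N1 | starting material
8 | 3-{[3-(benzyloxy)-4,5-dimethoxyphenyl]methoxy}propanoic pivalic anhydride (not isolated) | CC(C)(C)C(=O)OC(=O)CCOCc1cc(OC)c(OC)c(OCc2ccccc2)c1 | intermediate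
9 | (S)-4-benzyl-3-(3-{[3-(benzyloxy)-4,5-dimethoxyphenyl]methoxy}propanoyl)oxazolidin-2-one | O=C(CCOCc1cc(OC)c(OC)c(OCc2ccccc2)c1)N1C(=O)OC[C@@H]1Cc1ccccc1 | intermediate
10 | 4-(benzyloxy)-3-methoxybenzaldehyde | COc1cc(C=O)ccc1OCc1ccccc1 | starting material
11 | Z-dibutylboron enolate of 9 (not isolated) | CCCCB(CCCC)O/C(=C\COCc1cc(OC)c(OC)c(OCc2ccccc2)c1)N1C(=O)OC[C@@H]1Cc1ccccc1 | intermediate
12 | dibutylboron aldolate of 13 (not isolated) | O=C([C@@H](COCc1cc(OC)c(OC)c(OCc2ccccc2)c1)[C@H](OB(CCCC)CCCC)c1ccc(OCc2ccccc2)c(OC)c1)N1C(=O)OC[C@@H]1Cc1ccccc1 | intermediate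
13 | (S)-4-benzyl-3-[(2S,3S)-3-[4-(benzyloxy)-3-methoxyphenyl]-2-({[3-(benzyloxy)-4,5-dimethoxyphenyl]methoxy}methyl)-3-hydroxypropanoyl]oxazolidin-2-one | O=C([C@@H](COCc1cc(OC)c(OC)c(OCc2ccccc2)c1)[C@H](O)c1ccc(OCc2ccccc2)c(OC)c1)N1C(=O)OC[C@@H]1Cc1ccccc1 | intermediate
14 | tert-butyldimethylsilyl ether of 13, (2S,3S) | O=C([C@@H](COCc1cc(OC)c(OC)c(OCc2ccccc2)c1)[C@H](O[Si](C)(C)C(C)(C)C)c1ccc(OCc2ccccc2)c(OC)c1)N1C(=O)OC[C@@H]1Cc1ccccc1 | intermediate
15 | (2S,3S)-3-[4-(benzyloxy)-3-methoxyphenyl]-2-({[3-(benzyloxy)-4,5-dimethoxyphenyl]methoxy}methyl)-3-[(tert-butyldimethylsilyl)oxy]propanoic acid | OC(=O)[C@@H](COCc1cc(OC)c(OC)c(OCc2ccccc2)c1)[C@H](O[Si](C)(C)C(C)(C)C)c1ccc(OCc2ccccc2)c(OC)c1 | intermediate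
16 | mixed isobutyl carbonic anhydride of 15 (not isolated) | CC(C)COC(=O)OC(=O)[C@@H](COCc1cc(OC)c(OC)c(OCc2ccccc2)c1)[C@H](O[Si](C)(C)C(C)(C)C)c1ccc(OCc2ccccc2)c(OC)c1 | intermediate
17 | (3S,4S)-4-[4-(benzyloxy)-3-methoxyphenyl]-3-({[3-(benzyloxy)-4,5-dimethoxyphenyl]methoxy}methyl)-4-[(tert-butyldimethylsilyl)oxy]-1-diazobutan-2-one | [N-]=[N+]=CC(=O)[C@@H](COCc1cc(OC)c(OC)c(OCc2ccccc2)c1)[C@H](O[Si](C)(C)C(C)(C)C)c1ccc(OCc2ccccc2)c(OC)c1 | intermediate
18 | (3S,4S)-4-[4-(benzyloxy)-3-methoxyphenyl]-3-({[3-(benzyloxy)-4,5-dimethoxyphenyl]methoxy}methyl)-1-diazo-4-hydroxybutan-2-one | [N-]=[N+]=CC(=O)[C@@H](COCc1cc(OC)c(OC)c(OCc2ccccc2)c1)[C@H](O)c1ccc(OCc2ccccc2)c(OC)c1 | intermediate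
19 | (4S,5S)-5-[4-(benzyloxy)-3-methoxyphenyl]-4-({[3-(benzyloxy)-4,5-dimethoxyphenyl]methoxy}methyl)dihydrofuran-3(2H)-one, cis (not isolated) | COc1cc([C@H]2OCC(=O)[C@H]2COCc2cc(OCc3ccccc3)c(OC)c(OC)c2)ccc1OCc1ccccc1 | intermediate
20 | (4R,5S)-5-[4-(benzyloxy)-3-methoxyphenyl]-4-({[3-(benzyloxy)-4,5-dimethoxyphenyl]methoxy}methyl)dihydrofuran-3(2H)-one, trans | COc1cc([C@H]2OCC(=O)[C@@H]2COCc2cc(OCc3ccccc3)c(OC)c(OC)c2)ccc1OCc1ccccc1 | intermediate
21 | (1S,3aS,4R,6aR)-1-[4-(benzyloxy)-3-methoxyphenyl]-4-[3-(benzyloxy)-4,5-dimethoxyphenyl]dihydro-1H,3H-furo[3,4-c]furan-3a(4H)-ol | COc1cc([C@H]2OC[C@@]3(O)[C@@H]2CO[C@@H]3c2cc(OCc4ccccc4)c(OC)c(OC)c2)ccc1OCc1ccccc1 | intermediate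
22 | methyl (1S,3aS,4R,6aR)-1-[4-(benzyloxy)-3-methoxyphenyl]-4-[3-(benzyloxy)-4,5-dimethoxyphenyl]tetrahydro-1H,3H-furo[3,4-c]furan-3a(4H)-yl oxalate | COc1cc([C@H]2OC[C@@]3(OC(=O)C(=O)OC)[C@@H]2CO[C@@H]3c2cc(OCc4ccccc4)c(OC)c(OC)c2)ccc1OCc1ccccc1 | intermediate
23 | (1S,3aR,4S,6aR)-1-[4-(benzyloxy)-3-methoxyphenyl]-4-[3-(benzyloxy)-4,5-dimethoxyphenyl]tetrahydro-1H,3H-furo[3,4-c]furan | COc1cc([C@H]2OC[C@H]3[C@@H]2CO[C@@H]3c2cc(OCc4ccccc4)c(OC)c(OC)c2)ccc1OCc1ccccc1 | intermediate
24 | 4-[(1S,3aR,4S,6aR)-4-(3-hydroxy-4,5-dimethoxyphenyl)tetrahydro-1H,3H-furo[3,4-c]furan-1-yl]-2-methoxyphenol | COc1cc([C@H]2OC[C@H]3[C@@H]2CO[C@@H]3c2cc(O)c(OC)c(OC)c2)ccc1O | target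

## Step count and least certain steps

Total: 14 steps. Longest linear sequence: 14 steps (1 to 24); 4, 7 and 10 enter as purchased materials.

**Step 11 (key step).**
- Most likely to go wrong: deactivation of the excited carbonyl before it abstracts hydrogen. The channels are alpha-cleavage of the strained alpha-alkoxy ketone and energy or charge transfer to the two electron-rich, benzyloxy-substituted arenes. Closure of the biradical with ring B on the concave face is a lesser risk.
- Fallback: this changes the substrate that is irradiated, not the lamp or solvent. It eases the quenching and removes the benzyloxy hydrogens; it does not remove the alpha-cleavage channel. It sets out from 20 and comes back at 24. The two aryl benzyl ethers of 20 are hydrogenolysed over Pd/C in the presence of pyridine, which holds back cleavage of the alkyl benzylic ethers, to give the diphenol ketone F1. Acetylation (Ac2O, pyridine) gives the diacetate ketone F2, whose arenes are poorer donors and which carries no PhCH2O hydrogens. Irradiation as in step 11 should give the diacetyl 3a-hydroxy furofuran F3. The reagents of steps 12 and 13 then lead through the diacetyl methyl oxalate F4 to the diacetyl furofuran F5, and methanolysis (K2CO3, MeOH) gives 24. The final hydrogenolysis is no longer needed.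

**Step 13 (with step 12).**
- Most likely to go wrong: loss of the labile tertiary oxalate by hydrolysis or by acyl–oxygen cleavage back to 21, or slow fragmentation because the bridgehead radical is pyramidal and flanked by two beta-oxygens.
- Fallback: it sets out from 21 and comes back at 23. Oxalyl chloride converts 21 into the alkyl chlorooxalate F6. The sodium salt of N-hydroxypyridine-2-thione gives the mixed oxalate thiohydroxamate F7 (a Barton ester). Heating it in benzene with t-BuSH releases two molecules of carbon dioxide and the same C3a radical in a chain that needs no tin, and hydrogen transfer from the thiol gives 23.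

**Step 10.**
- Most likely to go wrong: attack of the carbenoid on the ether oxygen O5 (a five-membered oxonium ylide followed by a 1,2-shift of the ring B benzyl group) instead of O–H insertion, and beta-elimination of the ring B alkoxide from the C6a enolate during the base equilibration.
- Fallback: it avoids the carbenoid, sets out from 17 and comes back at 20. Anhydrous HCl in Et2O–THF at −20 °C converts the diazoketone into the silyloxy chloroketone F8. HF·pyridine removes the silyl group to give the hydroxy chloroketone F9. K2CO3 in acetone closes the ring by intramolecular Williamson etherification and equilibrates C6a in the same operation, giving 20. This also bypasses step 9.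

**Step 14.**
- Most likely to go wrong: over-reduction, that is hydrogenolysis of the benzylic C1–O2 or C4–O5 bond after the benzyl groups have gone.
- Fallback: it sets out from 23 and comes back at 24. Silane transfer (Pd(OAc)2, Et3SiH, Et3N, CH2Cl2) converts aryl benzyl ethers, but not alkyl benzylic ethers, into silyl ethers, giving the bis(triethylsilyl) ether F10. Bu4NF then releases 24.

## Further compounds

F1 | step 11 | (4R,5S)-5-(4-hydroxy-3-methoxyphenyl)-4-{[(3-hydroxy-4,5-dimethoxyphenyl)methoxy]methyl}dihydrofuran-3(2H)-one | COc1cc([C@H]2OCC(=O)[C@@H]2COCc2cc(O)c(OC)c(OC)c2)ccc1O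
F2 | step 11 | diacetate of F1, (4R,5S) | COc1cc([C@H]2OCC(=O)[C@@H]2COCc2cc(OC(C)=O)c(OC)c(OC)c2)ccc1OC(C)=O
F3 | step 11 | (1S,3aS,4R,6aR)-1-(4-acetoxy-3-methoxyphenyl)-4-(3-acetoxy-4,5-dimethoxyphenyl)dihydro-1H,3H-furo[3,4-c]furan-3a(4H)-ol | COc1cc([C@H]2OC[C@@]3(O)[C@@H]2CO[C@@H]3c2cc(OC(C)=O)c(OC)c(OC)c2)ccc1OC(C)=O
F4 | step 11 | methyl oxalate of F3 | COc1cc([C@H]2OC[C@@]3(OC(=O)C(=O)OC)[C@@H]2CO[C@@H]3c2cc(OC(C)=O)c(OC)c(OC)c2)ccc1OC(C)=O
F5 | step 11 | diacetate of 24, (1S,3aR,4S,6aR) | COc1cc([C@H]2OC[C@H]3[C@@H]2CO[C@@H]3c2cc(OC(C)=O)c(OC)c(OC)c2)ccc1OC(C)=O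
F6 | step 13 | chlorooxalate of 21 | COc1cc([C@H]2OC[C@@]3(OC(=O)C(Cl)=O)[C@@H]2CO[C@@H]3c2cc(OCc4ccccc4)c(OC)c(OC)c2)ccc1OCc1ccccc1
F7 | step 13 | mixed oxalate of 21 with N-hydroxypyridine-2-thione | COc1cc([C@H]2OC[C@@]3(OC(=O)C(=O)On4ccccc4=S)[C@@H]2CO[C@@H]3c2cc(OCc5ccccc5)c(OC)c(OC)c2)ccc1OCc1ccccc1
F8 | step 10 | (3S,4S)-4-[4-(benzyloxy)-3-methoxyphenyl]-3-({[3-(benzyloxy)-4,5-dimethoxyphenyl]methoxy}methyl)-4-[(tert-butyldimethylsilyl)oxy]-1-chlorobutan-2-one | ClCC(=O)[C@@H](COCc1cc(OC)c(OC)c(OCc2ccccc2)c1)[C@H](O[Si](C)(C)C(C)(C)C)c1ccc(OCc2ccccc2)c(OC)c1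
F9 | step 10 | (3S,4S)-4-[4-(benzyloxy)-3-methoxyphenyl]-3-({[3-(benzyloxy)-4,5-dimethoxyphenyl]methoxy}methyl)-1-chloro-4-hydroxybutan-2-one | ClCC(=O)[C@@H](COCc1cc(OC)c(OC)c(OCc2ccccc2)c1)[C@H](O)c1ccc(OCc2ccccc2)c(OC)c1
F10 | step 14 | bis(triethylsilyl) ether of 24 | COc1cc([C@H]2OC[C@H]3[C@@H]2CO[C@@H]3c2cc(O[Si](CC)(CC)CC)c(OC)c(OC)c2)ccc1O[Si](CC)(CC)CC
A1 | alternative 1 | (5R)-5-{[(1R,2S,5R)-2-isopropyl-5-methylcyclohexyl]oxy}furan-2(5H)-one | O=C1O[C@@H](O[C@@H]2C[C@H](C)CC[C@H]2C(C)C)C=C1
A2 | alternative 1 | 2-[3-(benzyloxy)-4,5-dimethoxyphenyl]-1,3-dithiane | COc1cc(C2SCCCS2)cc(OCc2ccccc2)c1OC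
A3 | alternative 1 | 3-[hydroxy(Ar-A)methyl]-4-[2-(Ar-B)-1,3-dithian-2-yl]-5-(menthyloxy)dihydrofuran-2(3H)-one | O=C1O[C@@H](O[C@@H]2C[C@H](C)CC[C@H]2C(C)C)[C@H](C2(c3cc(OCc4ccccc4)c(OC)c(OC)c3)SCCCS2)[C@H]1[C@H](O)c1ccc(OCc2ccccc2)c(OC)c1
A4 | alternative 2 | (1S,4S,2E)-1-[4-(benzyloxy)-3-methoxyphenyl]-4-[3-(benzyloxy)-4,5-dimethoxyphenyl]but-2-ene-1,4-diol | COc1cc([C@@H](O)/C=C/[C@H](O)c2cc(OCc3ccccc3)c(OC)c(OC)c2)ccc1OCc1ccccc1
A5 | alternative 2 | cis-fused 1-(Ar-A)-4-(Ar-B)-furo[3,4-c]furan-3,6-dione (bis-lactone, both aryl groups exo) | COc1cc([C@H]2OC(=O)[C@H]3[C@@H]2C(=O)O[C@@H]3c2cc(OCc4ccccc4)c(OC)c(OC)c2)ccc1OCc1ccccc1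
A6 | alternative 3 | 4-{1-[1-(Ar-A)-furo[3,4-c]furan-4-yl]vinyl}-2,3-dimethoxycyclobut-2-en-1-one (cyclobutenone carbon not defined) | COc1cc([C@H]2OC[C@H]3[C@@H]2CO[C@@H]3C(=C)C2C(=O)C(OC)=C2OC)ccc1OCc1ccccc1
A7 | alternative 3 | ring A O-benzyl ether of 24 (ring B hydroxyl free) | COc1cc([C@H]2OC[C@H]3[C@@H]2CO[C@@H]3c2cc(O)c(OC)c(OC)c2)ccc1OCc1ccccc1
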